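The bicyclo[3.2.1]octane core is disconnected at the bond between the methyl-bearing bridgehead C-5 and the bridging ketone C-8, back to an acyclic keto malonate whose only defined stereocentre is C-6. The feature exploited is that C-8 and C-2 are two carbonyls on one carbon (C-1, a prenylmalonate) and C-5 is the α-carbon of the C-4 methyl ketone. With KOtBu a reversible Dieckmann closure C-5→C-8 forms the cyclopentanone ring (C-1, C-8, C-5, C-6, C-7); only the isomer with acetyl and ester cis is drained by an irreversible Claisen closure C-3→C-2 of the six-membered ring. Both C-5 epimers and the prochiral malonate thus converge on one bicycle, C-6 placing its substituent exo.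

Key step: step 8

Remarks on the chemistry:
- Locants follow bicyclo[3.2.1]octane numbering of the target: C-1 prenyl bridgehead, C-2 ketone, C-3 acyl-bearing carbon, C-4 enol carbon, C-5 methyl bridgehead, C-6 hydroxypropyl-bearing carbon, C-7 methylene, C-8 bridging ketone.
- The target SMILES encodes a (2R)-2-methylbutanoyl group; (R)-2-methylbutanoic acid is assumed to be commercially available in high enantiomeric purity.
- The methyl-bearing carbon that becomes C-5 is carried as a mixture of epimers from the epoxide opening to the key step, which erases it; the SMILES leave this centre open.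
- The bicyclic 1,3-dione from the key step is drawn in its triketo form and will exist largely as enol tautomers.

Step 1
Reactants: 1 3-methylbut-2-en-1-ol (prenol)
Product: 2 [(2R)-3,3-dimethyloxiran-2-yl]methanol
Conditions: Ti(OiPr)4 (10 mol%), D-(−)-diethyl tartrate (12 mol%), tBuOOH (anhydrous, 2 equiv), 4 Å MS, CH2Cl2, −20 °C; non-aqueous work-up, distillation
Reagents that add atoms: tert-butyl hydroperoxide, CC(C)(C)OO
Why: Sharpless asymmetric epoxidation of a primary allylic alcohol; with the D-(−)-tartrate ligand the titanium-bound peroxide should deliver oxygen to the alkene face that gives the 2R epoxide, which sets the one stereocentre (later C-6) that the route has to preset.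

Step 2
Reactants: 2 [(2R)-3,3-dimethyloxiran-2-yl]methanol; 3 but-2-en-1-ylmagnesium chloride (crotylmagnesium chloride, commercial THF solution)
Product: 4 (2S)-2-[(2RS)-but-3-en-2-yl]-3-methylbutane-1,3-diol
Conditions: 3 (3 equiv), THF, −30 °C → rt; aq. NH4Cl
Reagents that add atoms: none
Why: Epoxide opening by an allylic Grignard reagent: after formation of the magnesium alkoxide the reagent should react through its γ-carbon (SE2′) at C-2, because the tertiary C-3 is closed to backside attack, so C-2 is inverted and becomes the later C-6, while the new methyl-bearing centre forms as both epimers without consequence.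

Step 3
Reactants: 4 (2S)-2-[(2RS)-but-3-en-2-yl]-3-methylbutane-1,3-diol
Product: 5 (2S)-2-[(2RS)-but-3-en-2-yl]-3-hydroxy-3-methylbutyl 4-methylbenzenesulfonate
Conditions: TsCl (1.1 equiv), pyridine, CH2Cl2, 0 °C
Reagents that add atoms: 4-methylbenzenesulfonyl chloride, Cc1ccc(cc1)S(Cl)(=O)=O
Why: Selective sulfonylation of the primary hydroxyl group; the tertiary alcohol is too hindered to react with TsCl under these conditions.

Step 4
Reactants: 5 (2S)-2-[(2RS)-but-3-en-2-yl]-3-hydroxy-3-methylbutyl 4-methylbenzenesulfonate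
Product: 6 (2S)-2-[(2RS)-but-3-en-2-yl]-3-methyl-3-[(triethylsilyl)oxy]butyl 4-methylbenzenesulfonate
Conditions: TESOTf (1.3 equiv), 2,6-lutidine (2 equiv), CH2Cl2, −78 → 0 °C
Reagents that add atoms: triethylsilyl trifluoromethanesulfonate, CC[Si](CC)(CC)OS(=O)(=O)C(F)(F)F
Why: Silylation of a tertiary alcohol with a silyl triflate; the silyl ether prevents oxetane formation and later lactonisation of the tertiary alkoxide onto the malonate esters.

Step 5
Reactants: 6 (2S)-2-[(2RS)-but-3-en-2-yl]-3-methyl-3-[(triethylsilyl)oxy]butyl 4-methylbenzenesulfonate; 7 dimethyl malonate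
Product: 8 dimethyl 2-{(2R)-2-[(2RS)-but-3-en-2-yl]-3-methyl-3-[(triethylsilyl)oxy]butyl}propanedioate
Conditions: 7 (3 equiv), NaH (2.8 equiv), NaI (0.2 equiv), DMF, 70 °C
Reagents that add atoms: none
Why: Malonic ester alkylation (SN2) at a β-branched primary carbon, run through the iodide formed in the flask (Finkelstein exchange) and with excess unhindered malonate anion to suppress dialkylation; the stereocentre is not involved.

Step 6
Reactants: 8 dimethyl 2-{(2R)-2-[(2RS)-but-3-en-2-yl]-3-methyl-3-[(triethylsilyl)oxy]butyl}propanedioate; 9 1-bromo-3-methylbut-2-ene (prenyl bromide)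
Product: 10 dimethyl 2-{(2R)-2-[(2RS)-but-3-en-2-yl]-3-methyl-3-[(triethylsilyl)oxy]butyl}-2-(3-methylbut-2-en-1-yl)propanedioate
Conditions: NaH (1.2 equiv), THF/DMF, 0 °C; 9 (1.5 equiv), 0 °C → rt
Reagents that add atoms: none
Why: Second malonic ester alkylation with a reactive allylic bromide builds the quaternary carbon that becomes C-1; its two esters are still equivalent, so no stereocentre is created here.

Step 7
Reactants: 10 dimethyl 2-{(2R)-2-[(2RS)-but-3-en-2-yl]-3-methyl-3-[(triethylsilyl)oxy]butyl}-2-(3-methylbut-2-en-1-yl)propanedioate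
Product: 11 dimethyl 2-(3-methylbut-2-en-1-yl)-2-{(2R)-3-methyl-2-[(2RS)-3-oxobutan-2-yl]-3-[(triethylsilyl)oxy]butyl}propanedioate
Conditions: PdCl2 (10 mol%), CuCl (1 equiv), O2 (1 atm), DMF/H2O 7:1, rt
Reagents that add atoms: water, O
Why: Tsuji–Wacker oxidation: the monosubstituted alkene is oxidised with Markovnikov selectivity to the methyl ketone, while the trisubstituted prenyl alkene should not react under these conditions.

Step 8
Reactants: 11 dimethyl 2-(3-methylbut-2-en-1-yl)-2-{(2R)-3-methyl-2-[(2RS)-3-oxobutan-2-yl]-3-[(triethylsilyl)oxy]butyl}propanedioate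
Product: 13 (1S,5R,6R)-5-methyl-1-(3-methylbut-2-en-1-yl)-6-{2-[(triethylsilyl)oxy]propan-2-yl}bicyclo[3.2.1]octane-2,4,8-trione, via cyclopentanone keto ester 12 (not isolated)
Conditions: KOtBu (3.5 equiv), THF (0.02 M), 0 → 40 °C; then cold 1 M HCl
Reagents that add atoms: none
Why: Under equilibrating alkoxide conditions the more substituted ketone enolate (C-5) attacks one malonate ester and expels methoxide (Dieckmann condensation, 5-(enolexo)-exo-trig), which forms the C-5–C-8 bond and cyclopentanone 12; 12 is a non-enolisable 1,3-dicarbonyl compound and reverts by retro-Claisen opening unless it reacts on. In the isomer of 12 that has the acetyl group at C-5 cis to the remaining ester at C-1 the acetyl enolate is acylated by that ester (Claisen condensation, 6-(enolendo)-exo-trig) and the 1,3-dione formed is deprotonated at once, which makes this second closure the irreversible exit; the closest known reaction type is the base-mediated closure of an α-acetyl group onto an α′-ester across a cycloalkanone to give bridged bicyclic 1,3-diones. The new stereocentres C-5 and C-1 need no preset control: both C-5 epimers of 11 give the same enolate, the two diastereotopic esters at C-1 exchange roles through the retro-Dieckmann equilibrium, and a one-carbon bridge can only span cis positions, so the relative configuration of C-1 and C-5 is fixed by the bicycle. The selectivity the step needs is the sense of this cis pair relative to C-6, that is exo versus endo placement of the silyloxypropyl group, and it should be exo because the three-carbon bridge is then built on the cyclopentanone face away from this large group. Excess KOtBu keeps the acetyl group of 12 as its enolate, which shields it from methoxide, and high dilution with fast five-ring closure should outrun seven-membered Claisen closure from the methyl enolate.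

Step 9
Reactants: 13 (1S,5R,6R)-5-methyl-1-(3-methylbut-2-en-1-yl)-6-{2-[(triethylsilyl)oxy]propan-2-yl}bicyclo[3.2.1]octane-2,4,8-trione; 14 (2R)-2-methylbutanoic acid
Product: 17 (1R,5R,6R)-4-hydroxy-6-(2-hydroxypropan-2-yl)-5-methyl-1-(3-methylbut-2-en-1-yl)-3-[(2R)-2-methylbutanoyl]bicyclo[3.2.1]oct-3-ene-2,8-dione (target), via enol ester 15 (not isolated), via silyl-protected triketone 16 (not isolated)
Conditions: 14 (1.3 equiv), DCC (1.4 equiv), DMAP (1.3 equiv), CH2Cl2, 0 °C → rt; filter, concentrate; then HF·pyridine, THF, 0 °C → rt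
Reagents that add atoms: none
Why: Steglich O-acylation of the 1,3-dione followed by DMAP-mediated O-to-C acyl shift (rearrangement of enol esters to 2-acyl-1,3-diones) should place the acyl group at C-3 without touching the ring stereocentres, the (2R) centre comes from the acid, and fluoride then removes the silyl ether.

Compound list
1 | 3-methylbut-2-en-1-ol | CC(C)=CCO | starting material
2 | [(2R)-3,3-dimethyloxiran-2-yl]methanol | OC[C@H]1OC1(C)C | intermediate
3 | but-2-en-1-ylmagnesium chloride | CC=CC[Mg]Cl | starting material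
4 | (2S)-2-[(2RS)-but-3-en-2-yl]-3-methylbutane-1,3-diol | OC[C@H](C(C)C=C)C(C)(C)O | intermediate
5 | (2S)-2-[(2RS)-but-3-en-2-yl]-3-hydroxy-3-methylbutyl 4-methylbenzenesulfonate | Cc1ccc(cc1)S(=O)(=O)OC[C@H](C(C)C=C)C(C)(C)O | intermediate
6 | (2S)-2-[(2RS)-but-3-en-2-yl]-3-methyl-3-[(triethylsilyl)oxy]butyl 4-methylbenzenesulfonate | Cc1ccc(cc1)S(=O)(=O)OC[C@H](C(C)C=C)C(C)(C)O[Si](CC)(CC)CC | intermediate
7 | dimethyl malonate | COC(=O)CC(=O)OC | starting material
8 | dimethyl 2-{(2R)-2-[(2RS)-but-3-en-2-yl]-3-methyl-3-[(triethylsilyl)oxy]butyl}propanedioate | COC(=O)C(C(=O)OC)C[C@H](C(C)C=C)C(C)(C)O[Si](CC)(CC)CC | intermediate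
9 | 1-bromo-3-methylbut-2-ene | CC(C)=CCBr | starting material
10 | dimethyl 2-{(2R)-2-[(2RS)-but-3-en-2-yl]-3-methyl-3-[(triethylsilyl)oxy]butyl}-2-(3-methylbut-2-en-1-yl)propanedioate | COC(=O)C(CC=C(C)C)(C(=O)OC)C[C@H](C(C)C=C)C(C)(C)O[Si](CC)(CC)CC | intermediate
11 | dimethyl 2-(3-methylbut-2-en-1-yl)-2-{(2R)-3-methyl-2-[(2RS)-3-oxobutan-2-yl]-3-[(triethylsilyl)oxy]butyl}propanedioate | COC(=O)C(CC=C(C)C)(C(=O)OC)C[C@H](C(C)C(C)=O)C(C)(C)O[Si](CC)(CC)CC | intermediate
12 | methyl (1R,3R,4R)-3-acetyl-3-methyl-1-(3-methylbut-2-en-1-yl)-2-oxo-4-{2-[(triethylsilyl)oxy]propan-2-yl}cyclopentane-1-carboxylate | CC(=O)[C@]1(C)C(=O)[C@@](CC=C(C)C)(C[C@H]1C(C)(C)O[Si](CC)(CC)CC)C(=O)OC | intermediate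
13 | (1S,5R,6R)-5-methyl-1-(3-methylbut-2-en-1-yl)-6-{2-[(triethylsilyl)oxy]propan-2-yl}bicyclo[3.2.1]octane-2,4,8-trione | C1C(=O)[C@]2(C)C(=O)[C@@](CC=C(C)C)(C[C@H]2C(C)(C)O[Si](CC)(CC)CC)C1=O | intermediate
14 | (2R)-2-methylbutanoic acid | CC[C@@H](C)C(=O)O | starting material
15 | (1S,5R,6R)-5-methyl-1-(3-methylbut-2-en-1-yl)-2,8-dioxo-6-{2-[(triethylsilyl)oxy]propan-2-yl}bicyclo[3.2.1]oct-3-en-4-yl (2R)-2-methylbutanoate (drawn as the O-4 enol ester; the O-2 regioisomer converges) | C1=C(OC(=O)[C@H](C)CC)[C@]2(C)C(=O)[C@@](CC=C(C)C)(C[C@H]2C(C)(C)O[Si](CC)(CC)CC)C1=O | intermediate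
16 | (1R,5R,6R)-4-hydroxy-5-methyl-1-(3-methylbut-2-en-1-yl)-3-[(2R)-2-methylbutanoyl]-6-{2-[(triethylsilyl)oxy]propan-2-yl}bicyclo[3.2.1]oct-3-ene-2,8-dione | CC[C@@H](C)C(=O)C1=C(O)[C@]2(C)C(=O)[C@@](CC=C(C)C)(C[C@H]2C(C)(C)O[Si](CC)(CC)CC)C1=O | intermediate
17 | (1R,5R,6R)-4-hydroxy-6-(2-hydroxypropan-2-yl)-5-methyl-1-(3-methylbut-2-en-1-yl)-3-[(2R)-2-methylbutanoyl]bicyclo[3.2.1]oct-3-ene-2,8-dione | CC[C@@H](C)C(=O)C1=C(O)[C@]2(C)C(=O)[C@@](CC=C(C)C)(C[C@H]2C(C)(C)O)C1=O | target

Total step count: 9
Longest linear sequence: 9 steps (from compound 1)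

Steps most likely to fail

Step 8. The substrate may leave the productive manifold before the second acylation. The kinetic methyl enolate may close to a seven-membered dione enolate that alkoxide cannot carry further, methoxide may remove the acetyl group by retro-Claisen attack, or the exo/endo discrimination in the second closure may be too small. The fallback sets out from 11 and comes back at 13 and closes the same bond last. Kinetic deprotonation of the methyl ketone (LDA, 2.2 equiv, THF, −78 °C → rt, high dilution) and Claisen closure onto one ester should give, after separation from its C-1 epimer, methyl (1S,5RS,6R)-5-methyl-1-(3-methylbut-2-en-1-yl)-2,4-dioxo-6-{2-[(triethylsilyl)oxy]propan-2-yl}cycloheptane-1-carboxylate F1. The dianion of F1 (LDA, 2.5 equiv, THF, −78 → 0 °C; the second deprotonation can only occur at C-5, the one γ-position that carries hydrogen) should then close the C-5–C-8 bond by transannular Dieckmann acylation and give 13 on acidification. The price is that C-1 is set without control in the ring closure to F1.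

Step 2. The allylic Grignard reagent may react through its α-carbon, magnesium may assist opening at the tertiary carbon, or the magnesium alkoxide may undergo Payne rearrangement before it is opened. The fallback replaces steps 1 and 2 and avoids the epoxide altogether. It uses none of compounds 1 to 3, sets out from commercial racemic 3-methylpent-4-enoic acid and (R)-4-benzyl-1,3-oxazolidin-2-one, and comes back at 4. N-Acylation through the mixed pivalic anhydride (PivCl, Et3N; lithiated oxazolidinone) gives (4R)-4-benzyl-3-[(3RS)-3-methylpent-4-enoyl]-1,3-oxazolidin-2-one F2. Evans alkylation of its chlorotitanium enolate (TiCl4, iPr2NEt, BnOCH2Cl, CH2Cl2, 0 °C), with the electrophile entering anti to the benzyl group of the auxiliary, should give (4R)-4-benzyl-3-{(2S)-2-[(benzyloxy)methyl]-3-methylpent-4-enoyl}-1,3-oxazolidin-2-one F3. Transesterification (MeOMgBr, MeOH/CH2Cl2, 0 °C) gives methyl (2S)-2-[(benzyloxy)methyl]-3-methylpent-4-enoate F4, double addition of MeMgBr (CeCl3, THF, −78 → 0 °C) gives (3S)-3-[(benzyloxy)methyl]-2,4-dimethylhex-5-en-2-ol F5, and reductive debenzylation (LiDBB, THF, −78 °C) gives 4.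

Step 9. The sequence may stall at the enol ester if the O-to-C acyl shift to the hindered C-3 is slow, and the acyl α-centre may epimerise through ketene formation from the acylpyridinium ion. The fallback sets out from 13 and comes back at 16. O-Methylation (Me2SO4, K2CO3, acetone) gives (1S,5R,6R)-4-methoxy-5-methyl-1-(3-methylbut-2-en-1-yl)-6-{2-[(triethylsilyl)oxy]propan-2-yl}bicyclo[3.2.1]oct-3-ene-2,8-dione F6 (its 2-methoxy regioisomer converges). Vinylic lithiation at C-3 (LiTMP, THF, −78 °C) and acylation with (2R)-2-methylbutanoyl chloride F7 (from 14 with oxalyl chloride and catalytic DMF) should give (1R,5R,6R)-4-methoxy-5-methyl-1-(3-methylbut-2-en-1-yl)-3-[(2R)-2-methylbutanoyl]-6-{2-[(triethylsilyl)oxy]propan-2-yl}bicyclo[3.2.1]oct-3-ene-2,8-dione F8. Demethylation (LiCl, DMSO, 120 °C) gives 16, which HF·pyridine converts to 17 as in step 9.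

Further compounds
F1 | step 8 | methyl (1S,5RS,6R)-5-methyl-1-(3-methylbut-2-en-1-yl)-2,4-dioxo-6-{2-[(triethylsilyl)oxy]propan-2-yl}cycloheptane-1-carboxylate | C1C(=O)C(C)[C@H](C(C)(C)O[Si](CC)(CC)CC)C[C@](CC=C(C)C)(C(=O)OC)C1=O
F2 | step 2 | (4R)-4-benzyl-3-[(3RS)-3-methylpent-4-enoyl]-1,3-oxazolidin-2-one | C=CC(C)CC(=O)N1[C@H](Cc2ccccc2)COC1=O
F3 | step 2 | (4R)-4-benzyl-3-{(2S)-2-[(benzyloxy)methyl]-3-methylpent-4-enoyl}-1,3-oxazolidin-2-one | C=CC(C)[C@@H](COCc1ccccc1)C(=O)N1[C@H](Cc2ccccc2)COC1=O
F4 | step 2 | methyl (2S)-2-[(benzyloxy)methyl]-3-methylpent-4-enoate | C=CC(C)[C@@H](COCc1ccccc1)C(=O)OC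
F5 | step 2 | (3S)-3-[(benzyloxy)methyl]-2,4-dimethylhex-5-en-2-ol | C=CC(C)[C@@H](COCc1ccccc1)C(C)(C)O
F6 | step 9 | (1S,5R,6R)-4-methoxy-5-methyl-1-(3-methylbut-2-en-1-yl)-6-{2-[(triethylsilyl)oxy]propan-2-yl}bicyclo[3.2.1]oct-3-ene-2,8-dione | C1=C(OC)[C@]2(C)C(=O)[C@@](CC=C(C)C)(C[C@H]2C(C)(C)O[Si](CC)(CC)CC)C1=O
F7 | step 9 | (2R)-2-methylbutanoyl chloride | CC[C@@H](C)C(Cl)=O
F8 | step 9 | (1R,5R,6R)-4-methoxy-5-methyl-1-(3-methylbut-2-en-1-yl)-3-[(2R)-2-methylbutanoyl]-6-{2-[(triethylsilyl)oxy]propan-2-yl}bicyclo[3.2.1]oct-3-ene-2,8-dione | CC[C@@H](C)C(=O)C1=C(OC)[C@]2(C)C(=O)[C@@](CC=C(C)C)(C[C@H]2C(C)(C)O[Si](CC)(CC)CC)C1=O
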